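**Plan**
- Retrosynthesis removes the two MOM ethers last. Before that it cuts the C7–C(=O) bond (aryllithium plus the Weinreb amide of 3-(4-methoxyphenyl)propanoic acid), the C5–CH2 bond of the prenyl group (aryllithium plus prenyl bromide), and then the O1–C2 bond of the dihydrofuran.
- Enabling feature: in the dihydrofuran ring the array O1–C2(H)–C(CH3)2OH is a constitutional isomer of the array O1–C(CH3)2–C3(H)OH of a 2,2-dimethylchroman-3-ol. Moving O1 from the dimethyl carbon to the carbinol carbon turns the six-membered pyran into the five-membered furan.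
- The chromanol goes back to a 2,2-dimethyl-2H-chromene (epoxide, then benzylic C–O hydrogenolysis), and the chromene to phloroglucinol and 3-methylbut-2-enal.
- Forward: the pyran ring is built first on the phloroglucinol ring, then contracted to the dihydrofuran; prenyl at C5, the acyl chain at C7 and deprotection follow. Both benzene rings are bought.
- Stereochemistry: the only stereocentre is set by Jacobsen epoxidation with (R,R)-(salen)MnCl (salen = N,N′-bis(3,5-di-tert-butylsalicylidene)-trans-cyclohexane-1,2-diamine dianion), which gives the 3R carbinol. One inversion in the ring contraction makes it 2S.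

Key step: step 5

Assumption: in the ring-contracted carbinol the proton between the two MOM ethers (H5) is metalated ahead of H7, because the acetal oxygens chelate lithium better than the ring ether oxygen; the tertiary hydroxyl is carried unprotected as its lithium alkoxide.

Step 1
Reactants: 1 phloroglucinol (benzene-1,3,5-triol, threefold excess); 2 3-methylbut-2-enal
Product: 4 2,2-dimethyl-2H-chromene-5,7-diol, via quinone methide 3 (not isolated)
Conditions: pyridine, 110 °C, slow addition of 2; excess 1 washed out with water; crude 4 used at once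
Reagents that add atoms: none
Why: Phenol–enal chromene annulation: Knoevenagel-type C-alkylation of the phloroglucinol nucleus by the enal with loss of water gives ortho-quinone methide 3, whose oxa-6π electrocyclisation closes the 2,2-dimethylpyran ring, and the excess of the water-soluble triol should hold the reaction at mono-annulation.

Step 2
Reactants: 4 2,2-dimethyl-2H-chromene-5,7-diol
Product: 5 5,7-bis(methoxymethoxy)-2,2-dimethyl-2H-chromene
Conditions: NaH, MOMCl, DMF, 0 °C → rt
Reagents that add atoms: chloromethyl methyl ether, COCCl
Why: Williamson-type O-alkylation: both sodium phenoxides should be alkylated on oxygen by the hard electrophile MOMCl, which protects the air-sensitive resorcinol unit and provides the two chelating directing groups for the later ortho-lithiations.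

Step 3
Reactants: 5 5,7-bis(methoxymethoxy)-2,2-dimethyl-2H-chromene
Product: 6 (3R,4R)-3,4-epoxy-5,7-bis(methoxymethoxy)-2,2-dimethylchromane
Conditions: (R,R)-(salen)MnCl (5 mol %), 4-phenylpyridine N-oxide (20 mol %), aq. NaOCl buffered to pH 11.3, CH2Cl2, 0 °C; filtered through basic alumina and used crude
Reagents that add atoms: sodium hypochlorite, [Na+].[O-]Cl
Why: Jacobsen epoxidation: the oxo-manganese species formed from the trivalent manganese complex and hypochlorite transfers oxygen to the cis, aryl-conjugated double bond of the 2,2-dimethylchromene, a privileged substrate class for this catalyst, and the (R,R) ligand should direct attack to the face that gives the 3R,4R epoxide, which sets the only stereocentre of the route.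

Step 4
Reactants: 6 (3R,4R)-3,4-epoxy-5,7-bis(methoxymethoxy)-2,2-dimethylchromane
Product: 7 (R)-5,7-bis(methoxymethoxy)-2,2-dimethylchroman-3-ol
Conditions: H2 (1 atm), Pd/C (10 wt %), EtOAc, solid NaHCO3, rt
Reagents that add atoms: none
Why: Hydrogenolysis of a benzylic C–O bond: zerovalent palladium on carbon should cleave only the activated C4–O bond of the epoxide, so C3 keeps its oxygen and its R configuration, while the aryl MOM ethers and the arene are inert under one atmosphere of hydrogen.

Step 5
Reactants: 7 (R)-5,7-bis(methoxymethoxy)-2,2-dimethylchroman-3-ol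
Product: 10 (S)-2-[4,6-bis(methoxymethoxy)-2,3-dihydrobenzofuran-2-yl]propan-2-ol, via chromanyl triflate 8 (not isolated), via oxiranium triflate 9 (not isolated)
Conditions: Tf2O (1.2 equiv), 2,6-lutidine (3 equiv), CH2Cl2, −78 °C; then THF/H2O (4:1) added cold, −78 °C → rt
Reagents that add atoms: water, O (trifluoromethanesulfonic anhydride, O=S(=O)(OS(=O)(=O)C(F)(F)F)C(F)(F)F, adds atoms only to intermediates 8 and 9)
Why: Triflic anhydride turns the secondary hydroxyl into triflate 8, and in the half-chair conformer with the C3–OTf bond pseudo-equatorial the O1–C2 bond lies anti-periplanar to it, so that on warming O1 displaces triflate from the rear to give the bridged aryloxiranium ion 9, which water opens at the dimethyl-substituted carbon with cleavage of the old O1–C2 bond. The closest known reaction type is the anchimerically assisted ring contraction of tetrahydropyran-3-yl and chroman-3-yl sulfonates, and of pyranoside 2-triflates to 2,5-anhydro sugars, a 1,2-shift of ring oxygen through an epoxonium ion. The dihydrofuran ring closes through the new O1–C bond in a 5-exo-tet sense, which is 3-exo-tet with respect to the transient oxirane ring, and the pyran ring is lost when water takes the tertiary carbon. The stereocentre is transferred under substrate control: the 3R carbinol carbon undergoes one SN2-type inversion and becomes C2 with S configuration, so the enantiomeric purity from step 3 should be carried over as long as no free secondary cation forms. The step needs oxygen migration to win over hydride shift from C4, methyl shift and elimination to the chromene, and needs water to attack the tertiary and not the secondary carbon of 9; the gem-dimethyl group favours both by stabilising positive charge at the migration origin, the hindered base 2,6-lutidine disfavours E2 loss of H4, and adding water before the triflate ionises should keep capture ahead of proton loss to the isopropenyl compound.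

Step 6
Reactants: 10 (S)-2-[4,6-bis(methoxymethoxy)-2,3-dihydrobenzofuran-2-yl]propan-2-ol; 11 prenyl bromide (1-bromo-3-methylbut-2-ene)
Product: 13 (S)-2-[4,6-bis(methoxymethoxy)-5-(3-methylbut-2-en-1-yl)-2,3-dihydrobenzofuran-2-yl]propan-2-ol, via C5 dilithio species 12 (not isolated)
Conditions: n-BuLi (2.3 equiv), THF, 0 °C; CuI (10 mol %), then 11, −78 → 0 °C; aq. NH4Cl
Reagents that add atoms: none
Why: Directed ortho-metalation and copper-catalysed allylic substitution: the first equivalent of base forms the lithium alkoxide, the second removes H5, the proton flanked by two chelating MOM ethers and therefore more readily metalated than H7 next to the ring oxygen, and the aryl nucleophile should displace bromide at the primary carbon of prenyl bromide without allylic transposition.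

Step 7
Reactants: 14 3-(4-methoxyphenyl)propanoic acid
Product: 16 N-methoxy-3-(4-methoxyphenyl)-N-methylpropanamide, via acyl imidazolide 15 (not isolated)
Conditions: CDI, CH2Cl2, rt; then MeNH(OMe)·HCl, rt
Reagents that add atoms: N,O-dimethylhydroxylamine hydrochloride, CNOC.Cl (1,1′-carbonyldiimidazole, O=C(n1ccnc1)n1ccnc1, adds atoms only to intermediate 15)
Why: Amide coupling through an acyl imidazolide: CDI activates the acid as 15 with loss of CO2, and N,O-dimethylhydroxylamine, freed from its hydrochloride by the liberated imidazole, should be acylated cleanly to the Weinreb amide.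

Step 8
Reactants: 13 (S)-2-[4,6-bis(methoxymethoxy)-5-(3-methylbut-2-en-1-yl)-2,3-dihydrobenzofuran-2-yl]propan-2-ol; 16 N-methoxy-3-(4-methoxyphenyl)-N-methylpropanamide
Product: 19 1-[(S)-2-(2-hydroxypropan-2-yl)-4,6-bis(methoxymethoxy)-5-(3-methylbut-2-en-1-yl)-2,3-dihydrobenzofuran-7-yl]-3-(4-methoxyphenyl)propan-1-one, via C7 dilithio species 17 (not isolated), via tetrahedral adduct 18 (not isolated)
Conditions: n-BuLi (2.3 equiv), TMEDA, THF, −20 → 0 °C; then 16, −78 → 0 °C; aq. NH4Cl
Reagents that add atoms: none
Why: Directed ortho-metalation and Weinreb ketone synthesis: with C5 blocked the only ring proton left is H7, flanked by the C6 MOM ether and O1, and the aryllithium should add once to the N-methoxy-N-methylamide to give the chelated tetrahedral adduct 18 (an inconsequential mixture at the new hemiaminal carbon), which collapses to the ketone only on aqueous quench, so no double addition is expected.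

Step 9
Reactants: 19 1-[(S)-2-(2-hydroxypropan-2-yl)-4,6-bis(methoxymethoxy)-5-(3-methylbut-2-en-1-yl)-2,3-dihydrobenzofuran-7-yl]-3-(4-methoxyphenyl)propan-1-one
Product: 20 1-[(S)-4,6-dihydroxy-2-(2-hydroxypropan-2-yl)-5-(3-methylbut-2-en-1-yl)-2,3-dihydrobenzofuran-7-yl]-3-(4-methoxyphenyl)propan-1-one (CNP0150199.1)
Conditions: HCl (ca. 1 M) in MeOH, rt → 35 °C, stopped as soon as 19 is consumed
Reagents that add atoms: none
Why: Acid-catalysed acetal cleavage (MOM removal by transacetalisation to dimethoxymethane): dilute HCl in methanol near room temperature should release both phenols, the one ortho to the ketone fastest, while the mild acid is meant to spare the tertiary alcohol and to keep the prenyl olefin from cyclising onto the flanking phenols.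

**Compound list**
1 | phloroglucinol | Oc1cc(O)cc(O)c1 | starting material
2 | 3-methylbut-2-enal | CC(C)=CC=O | starting material
3 | 3,5-dihydroxy-6-(3-methylbut-2-en-1-ylidene)cyclohexa-2,4-dien-1-one (ortho-quinone methide) | CC(C)=CC=C1C(=O)C=C(O)C=C1O | intermediate
4 | 2,2-dimethyl-2H-chromene-5,7-diol | CC1(C)C=Cc2c(O)cc(O)cc2O1 | intermediate
5 | 5,7-bis(methoxymethoxy)-2,2-dimethyl-2H-chromene | CC1(C)C=Cc2c(OCOC)cc(OCOC)cc2O1 | intermediate
6 | (3R,4R)-3,4-epoxy-5,7-bis(methoxymethoxy)-2,2-dimethylchromane | CC1(C)Oc2cc(OCOC)cc(OCOC)c2[C@H]2O[C@@H]12 | intermediate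
7 | (R)-5,7-bis(methoxymethoxy)-2,2-dimethylchroman-3-ol | CC1(C)Oc2cc(OCOC)cc(OCOC)c2C[C@H]1O | intermediate
8 | (R)-5,7-bis(methoxymethoxy)-2,2-dimethylchroman-3-yl trifluoromethanesulfonate | CC1(C)Oc2cc(OCOC)cc(OCOC)c2C[C@H]1OS(=O)(=O)C(F)(F)F | intermediate
9 | bridged aryloxiranium triflate (O1 bonded to C7a, to the S-configured former carbinol carbon and to the dimethyl carbon) | COCOc1cc(OCOC)c2c(c1)[O+]3[C@@H](C2)C3(C)C.[O-]S(=O)(=O)C(F)(F)F | intermediate
10 | (S)-2-[4,6-bis(methoxymethoxy)-2,3-dihydrobenzofuran-2-yl]propan-2-ol | COCOc1cc(OCOC)c2c(c1)O[C@H](C(C)(C)O)C2 | intermediate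
11 | prenyl bromide (1-bromo-3-methylbut-2-ene) | CC(C)=CCBr | starting material
12 | C5-lithio lithium alkoxide of 10 | COCOc1c([Li])c(OCOC)c2c(c1)O[C@H](C(C)(C)O[Li])C2 | intermediate
13 | (S)-2-[4,6-bis(methoxymethoxy)-5-(3-methylbut-2-en-1-yl)-2,3-dihydrobenzofuran-2-yl]propan-2-ol | COCOc1c(CC=C(C)C)c(OCOC)c2c(c1)O[C@H](C(C)(C)O)C2 | intermediate
14 | 3-(4-methoxyphenyl)propanoic acid | COc1ccc(CCC(=O)O)cc1 | starting material
15 | 1-(imidazol-1-yl)-3-(4-methoxyphenyl)propan-1-one (acyl imidazolide) | COc1ccc(CCC(=O)n2ccnc2)cc1 | intermediate
16 | N-methoxy-3-(4-methoxyphenyl)-N-methylpropanamide | COc1ccc(CCC(=O)N(C)OC)cc1 | intermediate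
17 | C7-lithio lithium alkoxide of 13 | COCOc1c(CC=C(C)C)c(OCOC)c2c(c1[Li])O[C@H](C(C)(C)O[Li])C2 | intermediate
18 | dilithium salt of the N-methoxy-N-methyl hemiaminal adduct of 17 and 16 (hemiaminal carbon unassigned) | COCOc1c(CC=C(C)C)c(OCOC)c2c(c1C(O[Li])(CCc1ccc(OC)cc1)N(C)OC)O[C@H](C(C)(C)O[Li])C2 | intermediate
19 | 1-[(S)-2-(2-hydroxypropan-2-yl)-4,6-bis(methoxymethoxy)-5-(3-methylbut-2-en-1-yl)-2,3-dihydrobenzofuran-7-yl]-3-(4-methoxyphenyl)propan-1-one | COCOc1c(CC=C(C)C)c(OCOC)c2c(c1C(=O)CCc1ccc(OC)cc1)O[C@H](C(C)(C)O)C2 | intermediate
20 | 1-[(S)-4,6-dihydroxy-2-(2-hydroxypropan-2-yl)-5-(3-methylbut-2-en-1-yl)-2,3-dihydrobenzofuran-7-yl]-3-(4-methoxyphenyl)propan-1-one | COc1ccc(CCC(=O)c2c(O)c(CC=C(C)C)c(O)c3c2O[C@H](C(C)(C)O)C3)cc1 | target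

**Step count**
Total: 9 steps. Longest linear sequence: 8 steps (steps 1–6, 8, 9); step 7 is a one-step side branch.

**Steps most likely to fail**

Step 5. Proton loss from the bridged ion may outrun capture by water, or the triflate may ionise before water is present, so that the contraction ends at the alkene stage. The fallback sets out from 7 and accepts this outcome. Activation with Tf2O and 2,6-lutidine in dry CH2Cl2, warmed to rt without water, should give (S)-4,6-bis(methoxymethoxy)-2-(prop-1-en-2-yl)-2,3-dihydrobenzofuran F1 by the same oxygen shift followed by loss of a methyl proton. Mukaiyama hydration of this 1,1-disubstituted olefin (Co(acac)2 cat., PhSiH3, O2, i-PrOH) then installs the tertiary hydroxyl with Markovnikov regiochemistry, leaves the stereocentre untouched and comes back to the route at 10.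

Step 3. The very electron-rich benzylic epoxide may open at C4 during reaction or isolation, under trace acid or the Lewis-acidic manganese complex, which would cost material and possibly enantiopurity. The fallback sets out from 5 and uses that lability. Non-asymmetric epoxidation with dimethyldioxirane in acetone at −20 °C gives rac-3,4-epoxy-5,7-bis(methoxymethoxy)-2,2-dimethylchromane F2. Catalytic ZnI2 in CH2Cl2 should then cause Meinwald rearrangement (ionisation at C4, 1,2-hydride shift) to 5,7-bis(methoxymethoxy)-2,2-dimethylchroman-3-one F3. Corey–Bakshi–Shibata reduction with the (S)-B-methyl oxazaborolidine and BH3·SMe2, where quaternary C2 is the large group and the benzylic CH2 the small one, is expected to give the R alcohol and comes back to the route at 7.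

Step 8. Deprotonation at the benzylic–allylic CH2 of the prenyl group may compete with ring metalation, and the hindered aryllithium may enolise the amide instead of adding to it. The fallback sets out from 10 and brings in the prenyl group last, which also removes the prenyl olefin from the acidic deprotection. Bromination with N-bromosuccinimide in CH2Cl2 at 0 °C should occur at the less hindered activated position and give (S)-2-[7-bromo-4,6-bis(methoxymethoxy)-2,3-dihydrobenzofuran-2-yl]propan-2-ol F4. Bromine–lithium exchange (n-BuLi, 2.2 equiv, THF, −78 °C) and trapping with amide 16 would give 1-[(S)-2-(2-hydroxypropan-2-yl)-4,6-bis(methoxymethoxy)-2,3-dihydrobenzofuran-7-yl]-3-(4-methoxyphenyl)propan-1-one F5. MOM removal with HCl in MeOH then gives 1-[(S)-4,6-dihydroxy-2-(2-hydroxypropan-2-yl)-2,3-dihydrobenzofuran-7-yl]-3-(4-methoxyphenyl)propan-1-one F6. Its only free ring position is C5, so classical C-prenylation of the acylphloroglucinol-type phenoxide with prenyl bromide 11 in cold aq. KOH should come back to the route at 20.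

**Further compounds**
F1 | step 5 | (S)-4,6-bis(methoxymethoxy)-2-(prop-1-en-2-yl)-2,3-dihydrobenzofuran | COCOc1cc(OCOC)c2c(c1)O[C@H](C(C)=C)C2
F2 | step 3 | rac-3,4-epoxy-5,7-bis(methoxymethoxy)-2,2-dimethylchromane | CC1(C)Oc2cc(OCOC)cc(OCOC)c2C2OC12
F3 | step 3 | 5,7-bis(methoxymethoxy)-2,2-dimethylchroman-3-one | CC1(C)Oc2cc(OCOC)cc(OCOC)c2CC1=O
F4 | step 8 | (S)-2-[7-bromo-4,6-bis(methoxymethoxy)-2,3-dihydrobenzofuran-2-yl]propan-2-ol | COCOc1cc(OCOC)c2c(c1Br)O[C@H](C(C)(C)O)C2
F5 | step 8 | 1-[(S)-2-(2-hydroxypropan-2-yl)-4,6-bis(methoxymethoxy)-2,3-dihydrobenzofuran-7-yl]-3-(4-methoxyphenyl)propan-1-one | COCOc1cc(OCOC)c2c(c1C(=O)CCc1ccc(OC)cc1)O[C@H](C(C)(C)O)C2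
F6 | step 8 | 1-[(S)-4,6-dihydroxy-2-(2-hydroxypropan-2-yl)-2,3-dihydrobenzofuran-7-yl]-3-(4-methoxyphenyl)propan-1-one | COc1ccc(CCC(=O)c2c(O)cc(O)c3c2O[C@H](C(C)(C)O)C3)cc1
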